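The numbers come from no measurement; the run is a simulation.

Take the charge and the questions first.

starting material 20 mM; partner 1.80 equiv; time 2.0 min

1. why nothing more happens at 2.0 min, or that something still does (it is still moving / all of the starting material has reacted / the partner has run out first)
2. amount of target at 2.0 min, in percent of the starting material charged
3. amount of open intermediate at 2.0 min, in percent of the starting material charged

- a doubled species enters its step squared and goes two at a time
- the reaction counts as stopped when no species that holds the starting material changes by six tenths of a point or more over the second half of the time
- run time (flask): 2.0 min

    starting material → open intermediate (k1 = 0.0093 s⁻¹)
    partner → second intermediate (k2 = 0.0061 s⁻¹)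
    open intermediate + second intermediate → target (k3 = 0.11 M⁻¹ s⁻¹)
    2 second intermediate → homo product (k4 = 0.060 M⁻¹ s⁻¹)

Starting material and partner each open by a first-order step. The two intermediates then couple to target, and second intermediate also doubles to homo product.

Turn the question round: what must be true for this flask to have stopped, or for target to lead? To stop, starting material must fall by less than the margin over the second half. Its half-life by step 1 alone is 1.2 min against a run of 2.0 min, so it falls by 24 percentage points. I call the flask still moving.

For target to lead, it must pass open intermediate. Integrate the coupling rate in closed form, with both intermediates unspent. Each opened fraction rises as one minus its exponential. Multiply the time integral of their product by the coupling constant and the partner charge. This gives Y, the unspent coupling share of the charge.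

6.86 % is my Y here. Losses of either intermediate lower the true target below it.

| Share of charge | Reckoned at 2.0 min |
|---|---|
| Opened | 67.2 % |
| Y | 6.86 % |

The opened share is ten times Y, so target does not lead. Open intermediate comes to about 60.4 % by my reckoning.

The forecast gives it is still moving, 5.8 % target and 61.4 % open intermediate, on these grounds: “Starting material is still falling fast, so the reaction is still moving.” Its target stands lower than my Y, and its open intermediate stands higher than mine.

The flask gives it is still moving, with 5.91 % target and 61.3 % open intermediate.

At 2.00 min, open intermediate in this flask is made 2.85 times faster than it is used up, each step taken net. Y stands 0.95 points above the target found in this flask. For the flask read at 30 s, Y comes to 0.171 %, and that flask holds 0.169 % target.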